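The flasks hold from 0.010 M to 0.040 M of starting complex under the same held gas, and you want the complex with two exchanged at 15 min.

| setting | ochre | amber | gamma | alpha | epsilon | zeta | eta |
|---|---|---|---|---|---|---|---|
| starting complex | 0.0064 M | 0.027 M | 0.030 M | 0.015 M | 0.020 M | 0.010 M | 0.040 M |
| gas | 4 mM (held) | 4 mM (held) | 4.0 mM (held) | 4.0 mM (held) | 4.0 mM (held) | 4.0 mM (held) | 4.0 mM (held) |
| remark | run made earlier | run made earlier |  |  |  |  |  |
| time |  |  | 15 min | 15 min | 15 min | 15 min | 15 min |

| run | time / min | complex with two exchanged / % | starting complex / % |
|---|---|---|---|
| ochre | 2.00 | 28.7 | 36.2 |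
| ochre | 4.00 | 62.7 | 2.6 |
| ochre | 6.00 | 41.8 | 0.2 |
| ochre | 8.00 | 25.2 | 0 |
| ochre | 10.0 | 11.7 | 1.4 |
| ochre | 12.0 | 6.9 | 0 |
| ochre | 15.0 | 1.8 | 0.5 |
| amber | 2.00 | 4.2 | 71.9 |
| amber | 4.00 | 10.9 | 42.9 |
| amber | 6.00 | 21.7 | 18.6 |
| amber | 8.00 | 32.6 | 4.9 |
| amber | 10.0 | 40.3 | 0 |
| amber | 12.0 | 28.6 | 0.3 |
| amber | 15.0 | 14.9 | 0 |

(scatter of a reading: 1 percentage point)

- the flasks put in order of amount of complex with two exchanged, in percent of the starting complex charged, best first, at 15 min (gamma / alpha / epsilon / zeta / eta)
- the amount of complex with two exchanged, in percent of the starting complex charged of the flask you put first, at 15 min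
- the amount of complex with two exchanged, in percent of the starting complex charged of the flask you put last, at 15 min

- at the start none of incoming ligand is dissolved
- the analysis behind the earlier runs scatters by 1 percentage point, standard deviation
- steps that have been proposed: complex with two exchanged + incoming ligand -> over-reaction product; starting complex + incoming ligand -> leaving ligand + complex with one exchanged; leaving ligand + starting complex -> side product; complex with one exchanged + incoming ligand -> leaving ligand + complex with two exchanged; gas <-> incoming ligand

Read amber first. Its starting complex stands at 71.9 %, 42.9 % and 18.6 % of the charge at 2.00 min, 4.00 min and 6.00 min. Each interval keeps a smaller share than the one before, so this isn't first order. It looks like a roughly steady amount taken per minute, which points to the supply of incoming ligand from the gas as the rate-limiting step. Call that amount, as read from amber, the drain, 3.60 mM/min. I assume the same drain in every flask under this gas and call the charge over the drain the flask's clearing time, though this is rough, since ochre loses its starting complex more slowly between 2.00 min and 4.00 min.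

My rule, for flasks under the same gas, is that the fall of a flask's complex with two exchanged follows that of a neighbouring run, slid later by the difference in clearing times. As a test, ochre and amber differ by 5.73 min in clearing time, and their top readings stand 6.00 min apart.

Now the ladder. Zeta's clearing time is 2.78 min. Amber's tail reads as a life of the complex with two exchanged of 5.03 min, longer than that. Eta's clearing time is 11.1 min, which is longer again but still short of 15 min. So I expect zeta far down its fall at the reading, and eta just after its top.

Sliding ochre by 1.00 min, I reckon zeta at 2.82 %. Sliding amber by 3.61 min gives eta 31.8 %. I take that as on the high side, because amber, with the larger charge, has a lower top reading than ochre, and eta's charge is larger again.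

The forecast, reasoning that “more concentrated flasks peak later”, gives eta > gamma > epsilon > alpha > zeta, with 25 % on top, below my figure, and 3.5 % last, above mine.

The flasks give eta > gamma > epsilon > alpha > zeta, with 30.3 % for eta and 2.88 % for zeta.

    complex with two exchanged + incoming ligand → over-reaction product (k = 1.80 /M/s)
    starting complex + incoming ligand → leaving ligand + complex with one exchanged (k = 34.0 /M/s)
    leaving ligand + starting complex → side product (k = 1.50 /M/s)
    complex with one exchanged + incoming ligand → leaving ligand + complex with two exchanged (k = 91.0 /M/s)
    gas ⇌ incoming ligand, rate k5*(csat - [incoming ligand]) (kL = 0.0110 /s)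

At 15.0 min eta holds 10.1 % of over-reaction product. Its clearing time of 11.1 min lies 3.89 min before the reading. Eta's neighbour with 0.010 M of starting complex has a clearing time of 2.78 min, which lies 12.2 min before the reading, and at 15.0 min it holds 2.88 % of complex with two exchanged beside 55.5 % of over-reaction product.

The readings come from a simulation for substances that don't exist; the scatter is artificial.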